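Cardopatine is cut at the two homotopic exocyclic bonds that link cyclobutane carbons C1 and C2 to the inner alkyne carbons. The twofold axis bisecting the C1–C2 and C3–C4 bonds of the four-membered ring makes both cuts equivalent. A single nickel-catalysed operation swaps both activated carboxyl groups of an enantiopure trans-cyclobutane-1,2-dicarboxylate for bithienylethynyl groups delivered from zinc. It forms both C(sp3)–C(sp) bonds and rebuilds each stereocentre under the control of its neighbour. The precursor is the (1R,2R) bis(redox-active ester). It is used as the tetrachloro-N-hydroxyphthalimide variant, because alkynylnickel species are weak reductants and need the more easily reduced ester.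

Key step: step 7

Assumption: quinidine is taken to deliver methanol to the carbonyl group on the (S)-configured ring carbon of the meso anhydride, its usual sense with cis-2,3-disubstituted succinic anhydrides; if the sign of rotation of the derived trans diacid showed the opposite sense, quinine would replace it and nothing else would change.

Step 1
Reactants: 1 cis-cyclobutane-1,2-dicarboxylic anhydride (meso)
Product: 2 (1R,2S)-2-(methoxycarbonyl)cyclobutane-1-carboxylic acid (cis half-ester)
Conditions: quinidine (1.1 equiv), MeOH (3 equiv), toluene, −55 °C; aq. HCl wash (alkaloid recovered by basification)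
Reagents that add atoms: methanol, CO
Why: Alkaloid-mediated desymmetrising alcoholysis of a meso anhydride, in which the quinuclidine nitrogen of quinidine activates methanol as a general base in a chiral environment and steers it to one of the two enantiotopic carbonyl groups, so that both stereocentres become fixed in absolute terms while the cis relation is inherited from 1.

Step 2
Reactants: 2 (1R,2S)-2-(methoxycarbonyl)cyclobutane-1-carboxylic acid
Product: 4 (1R,2R)-cyclobutane-1,2-dicarboxylic acid, via trans half-ester 3 (not isolated)
Conditions: NaOMe (2.5 equiv), MeOH, reflux; then 2 M aq. NaOH, 50 °C; then aq. HCl to pH 1, extraction, recrystallisation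
Reagents that add atoms: sodium hydroxide (NaOH), [Na+].[OH-]
Why: Enolate-mediated epimerisation followed by saponification, in which the carboxylate shields its own α-carbon C1 from deprotonation so that only the ester-bearing C2 equilibrates to the less strained trans arrangement, while any cis material left is hydrolysed to the meso diacid, which costs yield but not enantiopurity and is removed on crystallisation of 4.

Step 3
Reactants: 4 (1R,2R)-cyclobutane-1,2-dicarboxylic acid; 5 N-hydroxytetrachlorophthalimide (2.1 equiv)
Product: 6 bis(4,5,6,7-tetrachloro-1,3-dioxoisoindolin-2-yl) (1R,2R)-cyclobutane-1,2-dicarboxylate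
Conditions: N,N'-diisopropylcarbodiimide (2.2 equiv), DMAP (10 mol %), CH2Cl2, 0 °C to rt; filtration, short silica pad, trituration
Reagents that add atoms: none
Why: Steglich-type carbodiimide esterification, in which the trans diacid cannot collapse to a strained trans-fused anhydride so both carboxyl groups are activated independently, no bond at C1 or C2 is touched, and the small charge of DMAP together with the reluctance of a four-membered ring to carry an exocyclic enolate double bond should keep the α-centres intact.

Step 4
Reactants: 7 5-bromo-2,2'-bithiophene; 8 ethynyltrimethylsilane (1.3 equiv)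
Product: 9 5-[(trimethylsilyl)ethynyl]-2,2'-bithiophene
Conditions: PdCl2(PPh3)2 (2 mol %), CuI (4 mol %), Et3N/THF, 55 °C, Ar
Reagents that add atoms: none
Why: Sonogashira coupling through oxidative addition of zerovalent palladium into the unhindered thienyl C–Br bond, transmetalation from the copper acetylide and reductive elimination, with the silyl cap blocking a second coupling at the alkyne.

Step 5
Reactants: 9 5-[(trimethylsilyl)ethynyl]-2,2'-bithiophene
Product: 10 5-ethynyl-2,2'-bithiophene
Conditions: K2CO3 (0.2 equiv), MeOH/THF, rt, light excluded
Reagents that add atoms: none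
Why: Methoxide-catalysed protodesilylation of the C(sp)–Si bond is fast for arylalkynylsilanes and leaves the bithiophene untouched.

Step 6
Reactants: 10 5-ethynyl-2,2'-bithiophene
Product: 12 [(2,2'-bithiophen-5-yl)ethynyl]zinc chloride, via lithium acetylide 11 (not isolated)
Conditions: n-BuLi (1.0 equiv), THF, −78 °C; then ZnCl2 (1.05 equiv, THF solution), −78 °C to rt; used as the titrated THF solution of its LiCl complex, light excluded
Reagents that add atoms: zinc dichloride (ZnCl2), Cl[Zn]Cl; n-butyllithium, [Li]CCCC (lithium of 11 only)
Why: Acid–base lithiation followed by lithium-to-zinc transmetalation, in which the alkyne C–H is far more acidic than the thiophene C5'–H so one equivalent of base at low temperature should give only the acetylide, and ZnCl2 then turns it into a mild, ester-tolerant nucleophile.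

Step 7
Reactants: 6 bis(4,5,6,7-tetrachloro-1,3-dioxoisoindolin-2-yl) (1R,2R)-cyclobutane-1,2-dicarboxylate; 12 [(2,2'-bithiophen-5-yl)ethynyl]zinc chloride (6 equiv)
Product: 14 cardopatine, via mono-alkynylated ester 13 (not isolated)
Conditions: NiCl2·glyme (40 mol %, that is 20 mol % per ester), 4,4'-dimethoxy-2,2'-bipyridine (40 mol %), DMF/THF, rt, Ar, light excluded; aq. NH4Cl; chromatography in the dark
Reagents that add atoms: none
Why: A monovalent alkynylnickel complex, formed from NiCl2·glyme, the bipyridine and 12, gives one electron to a tetrachlorophthalimide ester of 6, N–O cleavage and loss of CO2 leave a secondary cyclobutyl radical, this radical is caught by a divalent alkynylnickel species, and reductive elimination from the trivalent nickel centre forges the C(sp3)–C(sp) bond, after which the same cycle runs on 13. The closest known reaction type is the nickel-catalysed decarboxylative alkynylation of redox-active esters with alkynylzinc halides (a radical Negishi-type coupling), established for secondary cycloalkyl acids as their tetrachlorophthalimide esters and here simply run on two ester groups of one molecule. No ring is closed. C1 is flattened and rebuilt anti to the bulky acyloxyimide group on the still intact C2, and C2 is then flattened and rebuilt anti to the new alkynyl arm on C1, so each centre is set by 1,2-induction from its neighbour and the (1R,2R) sense of 6 is handed on to 14. The selectivity that matters most is trans capture in the first coupling, because a cis-configured 13 would be steered to the (1S,2S) enantiomer, and it should be secured by the puckered four-membered ring, which holds the neighbouring ester over the syn face, and by the size of the ligated nickel; a syn capture in the second coupling would only give the separable meso cis isomer. Chemoselectivity for radical capture over β-hydride loss, acyl attack and acetylide homocoupling rests on the excess of 12, the mildness of zinc acetylides towards esters and strict exclusion of oxygen and light.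

Compound list
1 | cis-cyclobutane-1,2-dicarboxylic anhydride (meso 3-oxabicyclo[3.2.0]heptane-2,4-dione) | O=C1OC(=O)[C@H]2CC[C@@H]12 | starting material
2 | (1R,2S)-2-(methoxycarbonyl)cyclobutane-1-carboxylic acid | OC(=O)[C@@H]1CC[C@@H]1C(=O)OC | intermediate
3 | (1R,2R)-2-(methoxycarbonyl)cyclobutane-1-carboxylic acid (sodium salt in the flask) | OC(=O)[C@@H]1CC[C@H]1C(=O)OC | intermediate
4 | (1R,2R)-cyclobutane-1,2-dicarboxylic acid | OC(=O)[C@@H]1CC[C@H]1C(O)=O | intermediate
5 | N-hydroxytetrachlorophthalimide (4,5,6,7-tetrachloro-2-hydroxyisoindoline-1,3-dione) | ON1C(=O)c2c(Cl)c(Cl)c(Cl)c(Cl)c2C1=O | starting material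
6 | bis(4,5,6,7-tetrachloro-1,3-dioxoisoindolin-2-yl) (1R,2R)-cyclobutane-1,2-dicarboxylate | O=C(ON1C(=O)c2c(Cl)c(Cl)c(Cl)c(Cl)c2C1=O)[C@@H]1CC[C@H]1C(=O)ON1C(=O)c2c(Cl)c(Cl)c(Cl)c(Cl)c2C1=O | intermediate
7 | 5-bromo-2,2'-bithiophene | Brc1ccc(-c2cccs2)s1 | starting material
8 | ethynyltrimethylsilane | C#C[Si](C)(C)C | starting material
9 | 5-[(trimethylsilyl)ethynyl]-2,2'-bithiophene | C[Si](C)(C)C#Cc1ccc(-c2cccs2)s1 | intermediate
10 | 5-ethynyl-2,2'-bithiophene | C#Cc1ccc(-c2cccs2)s1 | intermediate
11 | lithium (2,2'-bithiophen-5-yl)acetylide | [Li]C#Cc1ccc(-c2cccs2)s1 | intermediate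
12 | [(2,2'-bithiophen-5-yl)ethynyl]zinc chloride | Cl[Zn]C#Cc1ccc(-c2cccs2)s1 | intermediate
13 | 4,5,6,7-tetrachloro-1,3-dioxoisoindolin-2-yl (1R,2R)-2-[(2,2'-bithiophen-5-yl)ethynyl]cyclobutane-1-carboxylate | O=C(ON1C(=O)c2c(Cl)c(Cl)c(Cl)c(Cl)c2C1=O)[C@@H]1CC[C@H]1C#Cc1ccc(-c2cccs2)s1 | intermediate
14 | cardopatine, (1R,2R)-1,2-bis[(2,2'-bithiophen-5-yl)ethynyl]cyclobutane | C(#C[C@@H]1CC[C@H]1C#Cc1ccc(-c2cccs2)s1)c1ccc(-c2cccs2)s1 | target

Total steps: 7. Longest linear sequence: 4 (steps 1, 2, 3, 7 or steps 4, 5, 6, 7).

Steps most likely to fail

1. Step 7.
- What may go wrong: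
  - Imperfect anti capture of the first radical would bleed material into the enantiomeric series.
  - Facial bias next to the slim alkynyl arm may be weak in the second capture.
  - The vicinal diester may lose both carboxyl groups by fragmentation towards an alkene.
  - The sequence may stall after one coupling.
  - The zinc acetylide may homocouple.
- Fallback: the two bonds are made one at a time, with a methyl ester as the silent partner, so that the first coupling can be purified before the second. The fallback sets out from 1.
  - Methanolysis under quinine in place of quinidine should give (1S,2R)-2-(methoxycarbonyl)cyclobutane-1-carboxylic acid F1.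
  - Carbodiimide esterification with 5 gives 2-methyl 1-(4,5,6,7-tetrachloro-1,3-dioxoisoindolin-2-yl) (1S,2R)-cyclobutane-1,2-dicarboxylate F2.
  - A single decarboxylative alkynylation with 12 under the catalyst of step 7 erases C1 and rebuilds it anti to the methyl ester, so no epimerisation is needed. This gives methyl (1R,2R)-2-[(2,2'-bithiophen-5-yl)ethynyl]cyclobutane-1-carboxylate F3.
  - Any cis isomer is removed from that ester by chromatography before it can be carried into the wrong enantiomer.
  - LiOH in aqueous THF gives (1R,2R)-2-[(2,2'-bithiophen-5-yl)ethynyl]cyclobutane-1-carboxylic acid F4.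
  - Esterification with 5 brings the sequence back to the route at 13, now isolated, which is coupled once more with 12 to give 14.

2. Step 1.
- What may go wrong: discrimination between the enantiotopic carbonyl groups of the small, flat bicyclic anhydride may be insufficient, or uncatalysed background methanolysis may compete. Either would cap the enantiopurity of everything downstream.
- Fallback: classical resolution in place of desymmetrisation. This also bypasses step 2. It sets out from 1 and comes back to the route at 4.
  - MeOH with catalytic H2SO4 at reflux gives dimethyl cis-cyclobutane-1,2-dicarboxylate F5.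
  - NaOMe in MeOH equilibrates this neutral diester to racemic dimethyl trans-cyclobutane-1,2-dicarboxylate F6.
  - Aqueous NaOH and then HCl give racemic trans-cyclobutane-1,2-dicarboxylic acid F7.
  - Fractional crystallisation with 1-phenylethylamine, using the enantiomer whose salt with the (1R,2R) diacid is the less soluble, gives 1-phenylethylammonium hydrogen (1R,2R)-cyclobutane-1,2-dicarboxylate F8. One trial crystallisation settles the choice.
  - Aqueous HCl releases 4 from the salt.

3. Step 3.
- What may go wrong:
  - An O-to-N acyl shift in the activated carbodiimide adduct may stall the second esterification.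
  - Base-induced α-epimerisation of the doubly activated diester would lead, through the meso cis form, to racemisation.
  - The product may hydrolyse on silica.
- Fallback: acylation through the acid chloride in place of carbodiimide dehydration. It sets out from 4 and comes back to the route at 6.
  - Oxalyl chloride with catalytic DMF in CH2Cl2 gives (1R,2R)-cyclobutane-1,2-dicarbonyl dichloride F9.
  - After evaporation this is added to 5 and pyridine in CH2Cl2 at −20 °C.
  - Compound 6 is collected by precipitation and washing rather than chromatography.

Further compounds
F1 | step 7 | (1S,2R)-2-(methoxycarbonyl)cyclobutane-1-carboxylic acid | OC(=O)[C@H]1CC[C@H]1C(=O)OC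
F2 | step 7 | 2-methyl 1-(4,5,6,7-tetrachloro-1,3-dioxoisoindolin-2-yl) (1S,2R)-cyclobutane-1,2-dicarboxylate | O=C(ON1C(=O)c2c(Cl)c(Cl)c(Cl)c(Cl)c2C1=O)[C@H]1CC[C@H]1C(=O)OC
F3 | step 7 | methyl (1R,2R)-2-[(2,2'-bithiophen-5-yl)ethynyl]cyclobutane-1-carboxylate | COC(=O)[C@@H]1CC[C@H]1C#Cc1ccc(-c2cccs2)s1
F4 | step 7 | (1R,2R)-2-[(2,2'-bithiophen-5-yl)ethynyl]cyclobutane-1-carboxylic acid | OC(=O)[C@@H]1CC[C@H]1C#Cc1ccc(-c2cccs2)s1
F5 | step 1 | dimethyl cis-cyclobutane-1,2-dicarboxylate (meso) | COC(=O)[C@@H]1CC[C@@H]1C(=O)OC
F6 | step 1 | racemic dimethyl trans-cyclobutane-1,2-dicarboxylate | COC(=O)[C@@H]1CC[C@H]1C(=O)OC.COC(=O)[C@H]1CC[C@@H]1C(=O)OC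
F7 | step 1 | racemic trans-cyclobutane-1,2-dicarboxylic acid | OC(=O)[C@@H]1CC[C@H]1C(O)=O.OC(=O)[C@H]1CC[C@@H]1C(O)=O
F8 | step 1 | 1-phenylethylammonium hydrogen (1R,2R)-cyclobutane-1,2-dicarboxylate (hand of the amine not drawn) | CC([NH3+])c1ccccc1.OC(=O)[C@@H]1CC[C@H]1C([O-])=O
F9 | step 3 | (1R,2R)-cyclobutane-1,2-dicarbonyl dichloride | ClC(=O)[C@@H]1CC[C@H]1C(Cl)=O
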